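| flask | substrate | reagent in the second phase | remark | time | volume of the second phase over the first |
|---|---|---|---|---|---|
| larch | 0.28 M | 0.22 M | run made earlier |  |  |
| oak | 0.44 M | 0.22 M | run made earlier |  |  |
| ash | 0.20 M | 0.44 M | run made earlier |  |  |
| flask | 0.20 M | 0.220 M |  | 15 min | 0.50 |

| run | time / min | target / % | substrate / % |
|---|---|---|---|
| larch | 0.667 | 1.4 | 97.6 |
| larch | 2.00 | 7.5 | 90.8 |
| larch | 3.00 | 9.0 | 85.0 |
| larch | 5.00 | 11.3 | 74.5 |
| larch | 6.00 | 10.7 | 74.9 |
| larch | 10.0 | 8.3 | 62.7 |
| oak | 0.667 | 1.3 | 98.5 |
| oak | 1.33 | 5.1 | 95.9 |
| oak | 2.00 | 8.0 | 90.5 |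
| oak | 3.00 | 9.6 | 84.3 |
| oak | 5.00 | 9.1 | 80.2 |
| oak | 10.0 | 6.0 | 70.6 |
| ash | 0.833 | 5.3 | 94.7 |
| ash | 2.50 | 18.8 | 75.7 |
| ash | 4.00 | 22.4 | 62.5 |
| ash | 6.00 | 19.6 | 51.9 |
| ash | 10.0 | 12.4 | 38.0 |

(standard deviation of a reading: 1 percentage point)

- amounts and yields of target count product in the second phase too
- in the second phase: reagent in the second phase, product in the second phase; everything else is in the first
- charges count per volume of the first phase; a concentration in a rate is the amount of a species over the volume of its own phase; every rate counts per litre of the first phase
- steps that have been proposed: target -> decomposed product; target <-> product in the second phase; substrate + reagent in the reaction phase <-> target; reagent in the reaction phase <-> reagent in the second phase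
- the earlier runs hold the two phases in the same ratio of volumes as the flask asked about

* how much target and product in the second phase together there is at 15 min, in percent of the substrate charged
* part of the substrate charged that has reacted at 15 min

A single first-order constant cannot hold the substrate in larch. In larch, its fractional loss reads 0.0660 min⁻¹ from 2.00 min to 5.00 min, then slows to 0.0345 min⁻¹ up to 10.0 min. So I carry a mean, a pseudo-first-order loss constant: the log of substrate charged over substrate left, divided by the time. At 10.0 min, larch reads 0.0467 min⁻¹. Oak, with the same reagent and more substrate, reads less, 0.0348 min⁻¹. I call the fall of this constant per mole per litre of substrate charged, reagent held, the charge drag: 0.0742 L mol⁻¹ min⁻¹. It is a reading and carries the scatter of the runs.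

The flask charges less substrate than larch, so I reckon that the drag lifts its constant to 0.0526 min⁻¹ at 10.0 min. Larch's late rate is 0.739 of its mean. I apply that factor to the flask's last stretch, which gives 0.0389 min⁻¹. Over 15 min, I reckon 48.7% left, so 51.3% reacted. I hold that late rate flat, so I expect this to be high.

The forecast gives 47% reacted and 5.5% of target, on the ground that “The flask resembles larch with less reagent drain”. Its conversion is lower than mine, and I take its target.

The flask gives 48.9% reacted and 6.81% of target, down from 11.1% at 7.50 min. So the flask still holds about half of its substrate.

    target → decomposed product (k = 0.434 min⁻¹)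
    target ⇌ product in the second phase, rate k2*([target] - [product in the second phase]/K2) per volume of the first phase (partition coefficient = 0.810, kL = 1.25 min⁻¹)
    substrate + reagent in the reaction phase ⇌ target (K = 1.56 L mol⁻¹, k = 0.823 L mol⁻¹ min⁻¹)
    reagent in the reaction phase ⇌ reagent in the second phase, rate k4*([reagent in the reaction phase] - [reagent in the second phase]/K4) per volume of the first phase (partition coefficient = 0.425, kL = 0.144 min⁻¹)

The flask's mean constant over 15 min comes to 0.0448 min⁻¹. For the neighbour charged with 0.050 M of substrate, time and reagent held, I add the drag, read at 10.0 min, on top of that: 0.0559 min⁻¹. Over 15 min I reckon this leaves 43.2% of its substrate. The neighbour gives 41.6% left, with 58.4% reacted.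

The earlier runs and the new flask are calculated with made-up constants, noise included.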